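**Strategy**

Cuts (drimane numbering): first the aryl ether bond O–C11 (Mitsunobu with scopoletin), then C9–C11 (Wittig–Still [2,3] shift from a C7 oxygen), then C3–C4 of ring A (radical addition of C4 to a C3 aldehyde), and last C10–C1 and C10–CH3 (two enolate alkylations), which leaves (S)-carvone.
Enabling feature: in ring A the gem-dimethyl carbon C4 lies between the ring-fusion methine C5 and the carbinol carbon C3, so ring A is an isopropenyl group on C5 hydroalkylated by an aldehyde on a three-carbon arm from C10; ring B (C5–C10 with the C8 methyl, the C7=C8 alkene and a substituted C9) already is the carvone skeleton.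
Forward: carvone supplies ring B; methylation and allylation build the quaternary C10, the enone is masked as the 7,8-epoxide, the allyl arm is oxidised to the C3 aldehyde, an iron-hydride HAT cyclization closes ring A as a trans-decalin, and the coumarin is attached last.
Stereochemistry: C5 is the carvone centre; it directs the allylation (C10) and the epoxidation (C7–O on the H5 face); that oxygen survives a Wharton transposition and passes C11 to the same face of C9 in the [2,3] shift; C3 is set by equatorial hydride delivery to the 3-ketone.

Key step: step 6

Remark: drimane numbering is used for the decalin (ring A = C1–C5 and C10, ring B = C5–C10, C11 on C9); in this numbering the target is (3S,5S,9S,10R), with the C3 hydroxyl and C11 both axial and anti to the C10 methyl, and the C3 hydroxyl is carried as a triethylsilyl ether from step 9 to step 14.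

**Route**

Step 1
Reactants: 1 (S)-(+)-carvone
Product: 3 6-methylcarvone as a mixture of C6 epimers, via carvone lithium dienolate 2 (not isolated)
Conditions: LiN(i-Pr)2, THF, −78 °C; then MeI, −78 to 0 °C
Reagents that add atoms: methyl iodide, CI
Why: Kinetic α'-deprotonation of the enone gives the cross-conjugated enolate 2, and its C-methylation is a standard enolate alkylation; the configuration of the new centre does not matter because it is planarised again in step 2.

Step 2
Reactants: 3 6-methylcarvone; 4 allyl bromide
Product: 6 6-allyl-6-methylcarvone (allyl trans to isopropenyl), via methylcarvone lithium enolate 5 (not isolated)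
Conditions: LiN(i-Pr)2, THF, −78 to −20 °C; then 4, DMPU, −78 °C to rt
Reagents that add atoms: none
Why: In this diastereoselective enolate alkylation the tetrasubstituted enolate 5 should be attacked by allyl bromide on the face opposite the neighbouring isopropenyl group, which places the allyl arm trans to isopropenyl and so fixes C10 with its methyl trans to H5.

Step 3
Reactants: 6 6-allyl-6-methylcarvone
Product: 7 7,8-epoxy ketone (epoxide oxygen trans to isopropenyl)
Conditions: 30% aq H2O2, NaOH (cat.), MeOH, 0 °C to rt
Reagents that add atoms: hydrogen peroxide, OO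
Why: Weitz–Scheffer nucleophilic epoxidation touches only the electron-poor enone alkene, and hydroperoxide should add to the β-carbon (C7) anti to the C5 isopropenyl group as it does with carvone itself, so the oxygen lies on the H5 face while the allyl and isopropenyl alkenes stay inert.

Step 4
Reactants: 7 7,8-epoxy ketone
Product: 9 epoxy keto primary alcohol (3-hydroxypropyl arm on C10), via B-alkyl disiamylborane 8 (not isolated)
Conditions: (Sia)2BH (made from BH3·THF and 2-methylbut-2-ene), THF, 0 °C; then aq NaOH, 30% H2O2, 0 °C
Reagents that add atoms: hydrogen peroxide, OO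
Why: Anti-Markovnikov hydroboration–oxidation with the bulky dialkylborane should select the monosubstituted allyl alkene over the 1,1-disubstituted, ring-flanked isopropenyl group, the ketone between two fully substituted carbons should not be reduced, and no stereocentre is formed.

Step 5
Reactants: 9 epoxy keto primary alcohol
Product: 10 epoxy keto aldehyde (3-oxopropyl arm on C10)
Conditions: Dess–Martin periodinane, CH2Cl2, rt
Reagents that add atoms: none
Why: Dess–Martin oxidation converts the primary alcohol to the aldehyde under near-neutral conditions that leave the epoxy ketone and the isopropenyl group untouched.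

Step 6
Reactants: 10 epoxy keto aldehyde
Product: 13 trans-fused 7,8-epoxy-3-hydroxy-11-nordriman-9-one as both C3 epimers, via tertiary C4 radical 11 (not isolated), via cyclised C3 oxy radical 12 (not isolated)
Conditions: Fe(acac)3 (0.5 equiv), PhSiH3 (2.5 equiv), degassed EtOH, 60 °C, high dilution
Reagents that add atoms: none
Why: Proposed new method: the iron hydride (acac)2Fe–H formed from Fe(acac)3 and PhSiH3 should transfer a hydrogen atom to the CH2 terminus of the isopropenyl group, the only electron-rich alkene in 10, to give the tertiary C4 radical 11, which adds to the aldehyde carbon to give the oxy radical 12; divalent iron reduces 12 to the alkoxide, ethanol protonates it, and trivalent iron is regenerated. The closest known reaction type is the Fe(acac)3/PhSiH3 HAT-initiated reductive cyclization of alkene-tethered ketones, supported by the 6-exo additions of alkyl radicals to aldehydes known under tin hydride conditions; the new element is the aldehyde as acceptor under HAT conditions. Ring A closes in the 6-exo-trig mode through a chair transition state with both reacting arms equatorial on ring B, and because C5 and C10 are already fixed with these arms trans, only the trans-fused decalin can form. The one new stereocentre, C3, is not under reliable control, since the carbonyl oxygen can sit pseudoequatorial or pseudoaxial in that chair, and it is corrected in steps 7 and 8. The step needs HAT to the isopropenyl alkene alone and ring closure faster than hydrogen delivery to 11 or β-scission of 12; this is secured by the masking of the enone as an epoxide (no Giese acceptor remains), by a tertiary, nucleophilic radical held next to the quaternary C10 with the aldehyde arm gauche to it, and by iron and protic solvent trapping the oxy radical.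

Step 7
Reactants: 13 epoxy hydroxy ketone (C3 epimers)
Product: 14 trans-fused 7,8-epoxy-11-nordrimane-3,9-dione
Conditions: Dess–Martin periodinane, CH2Cl2, rt
Reagents that add atoms: none
Why: Dess–Martin oxidation should take both C3 epimers to the same 3-ketone, with no epimerisable centre next to either carbonyl.

Step 8
Reactants: 14 epoxy diketone
Product: 15 epoxy ketone with axial C3 alcohol (3S)
Conditions: LiBH(s-Bu)3 (1.1 equiv), THF, −78 °C; then H2O
Reagents that add atoms: none
Why: In this hindered-borohydride ketone reduction the reagent should approach the ring A carbonyl along the equatorial trajectory, as with 4,4-dimethyl-3-keto terpenoids, to give the axial C3 alcohol anti to the C10 methyl, and with about one equivalent at −78 °C the C9 carbonyl between two fully substituted carbons should stay untouched.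

Step 9
Reactants: 15 axial C3 alcohol
Product: 16 C3 triethylsilyl ether of the epoxy ketone
Conditions: Et3SiOTf, 2,6-lutidine, CH2Cl2, −78 to 0 °C
Reagents that add atoms: triethylsilyl trifluoromethanesulfonate, CC[Si](CC)(CC)OS(=O)(=O)C(F)(F)F
Why: Silylation with a silyl triflate and a hindered base is the standard way to cap a hindered axial secondary alcohol, and the triethylsilyl ether keeps O3 out of the etherification of step 11 yet is easy to remove at the end.

Step 10
Reactants: 16 silylated epoxy ketone
Product: 18 allylic alcohol (C8=C9 alkene and axial C7–OH on the H5 face), via epoxy hydrazone 17 (not isolated)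
Conditions: N2H4·H2O (excess), AcOH (cat.), MeOH, 0 °C to rt
Reagents that add atoms: none
Why: In the Wharton transposition the hydrazone 17 should open the epoxide and lose N2, which moves the alkene to C8=C9, makes C9 a CH and never breaks the C7–O bond, so the C7 configuration is retained.

Step 11
Reactants: 18 allylic alcohol; 19 tributyl(iodomethyl)stannane
Product: 21 C7 (tributylstannyl)methyl ether, via potassium C7 alkoxide 20 (not isolated)
Conditions: KH, THF, 0 °C; then 19, 0 °C to rt
Reagents that add atoms: none
Why: Williamson etherification of the potassium alkoxide 20 with the reactive iodomethylstannane should occur at the only free hydroxyl and changes no stereocentre.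

Step 12
Reactants: 21 C7 stannylmethyl ether
Product: 23 (3S,5S,9S,10R)-3-(triethylsilyloxy)drim-7-en-11-ol, via lithiomethyl ether 22 (not isolated)
Conditions: n-BuLi, THF, −78 to −20 °C; then H2O
Reagents that add atoms: none
Why: Tin–lithium exchange gives the α-alkoxymethyllithium 22, whose Wittig–Still [2,3]-sigmatropic shift is suprafacial, so the CH2O carbon should be delivered to C9 on the face of the pseudoaxial C7–O bond (anti to the C10 methyl), which sets C9 and returns the alkene to C7=C8.

Step 13
Reactants: 23 silylated primary alcohol; 24 scopoletin
Product: 25 triethylsilyl ether of the target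
Conditions: PPh3, DIAD, THF, 0 °C to rt
Reagents that add atoms: none
Why: Mitsunobu etherification should join the primary C11 alcohol to the acidic 7-hydroxyl of scopoletin without touching a stereocentre, C11 being a CH2 group.

Step 14
Reactants: 25 silylated target
Product: 26 target CNP0218138.1
Conditions: HF·pyridine, THF, 0 °C to rt
Reagents that add atoms: none
Why: Fluoride-mediated desilylation should free the C3 alcohol while the coumarin lactone, the aryl ether and the trisubstituted alkene are stable to buffered HF.

**Compound list**

1 | (S)-(+)-carvone, (5S)-2-methyl-5-(prop-1-en-2-yl)cyclohex-2-en-1-one | O=C1C(C)=CC[C@H](C(C)=C)C1 | starting material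
2 | lithium cross-conjugated dienolate of carvone (C1=C6, formed in the flask) | [Li]OC1=C[C@@H](C(C)=C)CC=C1C | intermediate
3 | 6-methylcarvone, (5S)-2,6-dimethyl-5-(prop-1-en-2-yl)cyclohex-2-en-1-one, both C6 epimers | O=C1C(C)=CC[C@H](C(C)=C)C1C | intermediate
4 | allyl bromide | C=CCBr | starting material
5 | lithium enolate of 6-methylcarvone (C1=C6 tetrasubstituted, formed in the flask) | [Li]OC1=C(C)[C@@H](C(C)=C)CC=C1C | intermediate
6 | (5R,6R)-6-allyl-2,6-dimethyl-5-(prop-1-en-2-yl)cyclohex-2-en-1-one, allyl trans to isopropenyl | O=C1C(C)=CC[C@H](C(C)=C)[C@@]1(C)CC=C | intermediate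
7 | 2,3-epoxide of 6 (drimane C7–C8), oxygen cis to allyl and trans to isopropenyl | O=C1[C@@]2(C)O[C@H]2C[C@H](C(C)=C)[C@@]1(C)CC=C | intermediate
8 | bis(3-methylbutan-2-yl)borane adduct at the allyl terminus of 7 (formed in the flask) | O=C1[C@@]2(C)O[C@H]2C[C@H](C(C)=C)[C@@]1(C)CCCB(C(C)C(C)C)C(C)C(C)C | intermediate
9 | epoxy ketone with a 3-hydroxypropyl arm on C10 | O=C1[C@@]2(C)O[C@H]2C[C@H](C(C)=C)[C@@]1(C)CCCO | intermediate
10 | epoxy keto aldehyde with a 3-oxopropyl arm on C10 | O=C1[C@@]2(C)O[C@H]2C[C@H](C(C)=C)[C@@]1(C)CCC=O | intermediate
11 | tertiary C4 radical (2-propyl radical on C5, formed in the flask) | O=C1[C@@]2(C)O[C@H]2C[C@H]([C](C)C)[C@@]1(C)CCC=O | intermediate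
12 | ring-closed C3 oxy radical (formed in the flask) | O=C1[C@@]2(C)O[C@H]2C[C@@H]3C(C)(C)C([O])CC[C@]31C | intermediate
13 | trans-fused 7,8-epoxy-3-hydroxy-11-nordriman-9-one, both C3 epimers | O=C1[C@@]2(C)O[C@H]2C[C@@H]3C(C)(C)C(O)CC[C@]31C | intermediate
14 | trans-fused 7,8-epoxy-11-nordrimane-3,9-dione | O=C1[C@@]2(C)O[C@H]2C[C@@H]3C(C)(C)C(=O)CC[C@]31C | intermediate
15 | (3S)-7,8-epoxy-3-hydroxy-11-nordriman-9-one, hydroxyl axial and anti to the C10 methyl | O=C1[C@@]2(C)O[C@H]2C[C@@H]3C(C)(C)[C@@H](O)CC[C@]31C | intermediate
16 | C3 triethylsilyl ether of 15 | O=C1[C@@]2(C)O[C@H]2C[C@@H]3C(C)(C)[C@@H](O[Si](CC)(CC)CC)CC[C@]31C | intermediate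
17 | C9 hydrazone of 16 (formed in the flask) | NN=C1[C@@]2(C)O[C@H]2C[C@@H]3C(C)(C)[C@@H](O[Si](CC)(CC)CC)CC[C@]31C | intermediate
18 | 3-(triethylsilyloxy)-11-nordrim-8-en-7-ol, C7 hydroxyl axial on the H5 face | C1=C(C)[C@@H](O)C[C@@H]2C(C)(C)[C@@H](O[Si](CC)(CC)CC)CC[C@]21C | intermediate
19 | tributyl(iodomethyl)stannane | CCCC[Sn](CCCC)(CCCC)CI | starting material
20 | potassium C7 alkoxide of 18 (formed in the flask) | C1=C(C)[C@@H](O[K])C[C@@H]2C(C)(C)[C@@H](O[Si](CC)(CC)CC)CC[C@]21C | intermediate
21 | C7 (tributylstannyl)methyl ether of 18 | C1=C(C)[C@@H](OC[Sn](CCCC)(CCCC)CCCC)C[C@@H]2C(C)(C)[C@@H](O[Si](CC)(CC)CC)CC[C@]21C | intermediate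
22 | C7 lithiomethyl ether (formed in the flask) | C1=C(C)[C@@H](OC[Li])C[C@@H]2C(C)(C)[C@@H](O[Si](CC)(CC)CC)CC[C@]21C | intermediate
23 | (3S,5S,9S,10R)-3-(triethylsilyloxy)drim-7-en-11-ol, C11 anti to the C10 methyl | OC[C@H]1C(C)=CC[C@@H]2C(C)(C)[C@@H](O[Si](CC)(CC)CC)CC[C@]21C | intermediate
24 | scopoletin (7-hydroxy-6-methoxycoumarin) | COc1cc2ccc(=O)oc2cc1O | starting material
25 | C3 triethylsilyl ether of the target | COc1cc2ccc(=O)oc2cc1OC[C@H]1C(C)=CC[C@@H]2C(C)(C)[C@@H](O[Si](CC)(CC)CC)CC[C@]21C | intermediate
26 | CNP0218138.1, 7-{[(3S,5S,9S,10R)-3-hydroxydrim-7-en-11-yl]oxy}-6-methoxycoumarin | COc1cc2ccc(=O)oc2cc1OC[C@H]1C(C)=CC[C@@H]2C(C)(C)[C@@H](O)CC[C@]21C | target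

**Count and risks**

Total step count: 14. Longest linear sequence: 14 steps, from (S)-carvone 1 to 26; compounds 4, 19 and 24 are bought and enter in steps 2, 11 and 13.

Steps most likely to fail:

1. Step 6 (proposed new method). The C4 radical may be reduced before it cyclises, the aldehyde may be reduced or acetalised in the silane and ethanol medium, or the carbonyl addition may revert by β-scission before the oxy radical is trapped. The fallback uses known chemistry and changes the acceptor to a nitrile, for which HAT-initiated cyclization of alkene-tethered nitriles under Fe(acac)3/PhSiH3 is documented. It sets out from aldehyde 10: I2 in aqueous NH3 and THF should convert the formyl group into the nitrile and give the epoxy keto nitrile F1. Treating F1 with Fe(acac)3 and PhSiH3 in EtOH at 60 °C should close ring A by 6-exo addition of the C4 radical to the nitrile carbon and give the cyclic N–H ketimine F2. Mild aqueous acid work-up (oxalic acid or silica gel) hydrolyses F2 to the diketone 14, where the route is rejoined and step 7 is no longer needed.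

2. Step 10. Hydrazone formation may fail at a carbonyl flanked by two fully substituted carbons, and hydrazine may attack the epoxide instead. The fallback replaces the hydrazone by a radical fragmentation and sets out from 16. LiAlH4 in Et2O at −78 °C should reduce the C9 ketone to the epoxy alcohol F3 (either C9 epimer serves), and NaH, CS2 and MeI should convert F3 into the S-methyl xanthate F4. Bu3SnH with AIBN in refluxing toluene then generates the C9 radical, which opens the adjacent epoxide to the allylic oxy radical; hydrogen transfer from the stannane gives the allylic alcohol 18 with the C7–O bond untouched, where the route is rejoined.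

3. Step 12. The [2,3] shift must form a bond to C9 next to the quaternary C10, so a [1,2] shift or simple protonation of the carbanion to a methyl ether may compete. The fallback uses a thermal carbene [2,3] shift and sets out from 18. Heating with N,N-dimethylformamide dimethyl acetal in xylene at 140 °C (Büchi rearrangement) should deliver the amide carbon suprafacially from O7 to C9 and give the N,N-dimethyl amide F5 with the alkene at C7=C8. LiBHEt3 in THF should reduce F5 to the primary alcohol 23, where the route is rejoined.

**Further compounds**

F1 | step 6 | epoxy keto nitrile (2-cyanoethyl arm on C10) | O=C1[C@@]2(C)O[C@H]2C[C@H](C(C)=C)[C@@]1(C)CCC#N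
F2 | step 6 | trans-fused 7,8-epoxy-3-imino-11-nordriman-9-one (N–H ketimine) | O=C1[C@@]2(C)O[C@H]2C[C@@H]3C(C)(C)C(=N)CC[C@]31C
F3 | step 10 | 7,8-epoxy-3-(triethylsilyloxy)-11-nordriman-9-ol, either C9 epimer | OC1[C@@]2(C)O[C@H]2C[C@@H]3C(C)(C)[C@@H](O[Si](CC)(CC)CC)CC[C@]31C
F4 | step 10 | O-C9 S-methyl xanthate of F3 | CSC(=S)OC1[C@@]2(C)O[C@H]2C[C@@H]3C(C)(C)[C@@H](O[Si](CC)(CC)CC)CC[C@]31C
F5 | step 12 | N,N-dimethyl 3-(triethylsilyloxy)drim-7-en-11-amide, amide carbon anti to the C10 methyl | CN(C)C(=O)[C@H]1C(C)=CC[C@@H]2C(C)(C)[C@@H](O[Si](CC)(CC)CC)CC[C@]21C
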